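**Retrosynthetic overview**

- Feature addressed: in the middle flavan, ring A has C5–H (no oxygen) yet is bonded through C8 (between O1 and C7–OH) to C4 of the upper unit, and ring C carries the triad C2‑aryl/C3‑OH cis, C3‑OH/C4‑aryl trans. The middle unit is therefore carried as a phloroglucinol‑type ring with O5 tagged, and C5–H is the last bond formed: hydrogenolysis of C5–OTf together with eleven benzyl ethers and a C8–Br cap.
- Upper C4–middle C8 bond: cationic coupling of an 8‑bromo‑capped epicatechin C4 ether with C8 of the O5‑tagged ring of the middle–lower dimer.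
- Middle C4–lower C8 bond with C3 and C4 of the middle unit (key): arylative opening of a 2,3‑cis 3α,4α‑epoxyflavan made in the flask from a (+)‑taxifolin‑derived trans 4‑hydroxy‑3‑mesylate. The carbonyl oxygen becomes the 3α‑OH (1,2‑oxygen transposition, inversion at C3) and catechin C8 enters at 4β.
- The C4=O···HO–C5 chelate of taxifolin singles out O5 for the allyl tag, the one point where the middle unit differs from a benzylated epicatechin unit.
- Ring order: all three pyran rings come from the chiral pool; only the oxirane C3–O–C4 of the middle unit is closed and opened (step 9).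

Key step: step 9

Assumption: the SMILES is read as epicatechin‑(4β→8)‑epifisetinidol‑(4β→8)‑catechin (all C2 R with 2‑aryl α; upper and middle units 2,3‑cis‑3,4‑trans, lower unit 2,3‑trans); α/β follow flavan usage, and (+)‑catechin, (−)‑epicatechin and (+)‑taxifolin are bought.

**Route**

Step 1
Reactants: 1 (+)-catechin
Product: 2 5,7,3',4'-tetra-O-benzyl-(+)-catechin
Conditions: BnBr (4.4 equiv), K2CO3, DMF, 0 °C → rt, Ar
Reagents that add atoms: benzyl bromide, BrCc1ccccc1
Why: Williamson ether synthesis in which carbonate deprotonates only the four phenols, so the aliphatic 3-OH stays free and C2/C3 are untouched.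

Step 2
Reactants: 3 (−)-epicatechin
Product: 4 5,7,3',4'-tetra-O-benzyl-(−)-epicatechin
Conditions: BnBr (4.4 equiv), K2CO3, DMF, 0 °C → rt, Ar
Reagents that add atoms: benzyl bromide, BrCc1ccccc1
Why: Williamson ether synthesis of the four phenols under carbonate, which leaves the 3-OH and the 2,3-cis stereocentres unchanged.

Step 3
Reactants: 4 5,7,3',4'-tetra-O-benzyl-(−)-epicatechin
Product: 5 8-bromo-5,7,3',4'-tetra-O-benzyl-(−)-epicatechin
Conditions: NBS (1.0 equiv), CH2Cl2, −78 → 0 °C
Reagents that add atoms: N-bromosuccinimide, O=C1CCC(=O)N1Br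
Why: electrophilic aromatic bromination at C8, the more accessible nucleophilic site of the 5,7-dibenzyloxy A ring; the bromine caps the future upper unit against self-condensation and leaves in step 13.

Step 4
Reactants: 5 8-bromo-5,7,3',4'-tetra-O-benzyl-(−)-epicatechin
Product: 6 8-bromo-4β-(2-ethoxyethoxy)-5,7,3',4'-tetra-O-benzyl-(−)-epicatechin (2,3-cis-3,4-trans)
Conditions: DDQ (2 equiv), 2-ethoxyethanol (5 equiv), CH2Cl2, rt
Reagents that add atoms: 2-ethoxyethanol, OCCOCC
Why: DDQ benzylic oxidation (hydride abstraction at C4, cation stabilised by O1/O5/O7) with capture by the alcohol trans to the 3α-OH; the C4 configuration is of no consequence because step 10 passes through the same cation.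

Step 5
Reactants: 7 (+)-taxifolin, (2R,3R)-dihydroquercetin
Product: 8 7,3',4'-tri-O-benzyl-(+)-taxifolin (5-OH and 3-OH free)
Conditions: BnBr (3.1 equiv), K2CO3, DMF, rt, Ar, dark
Reagents that add atoms: benzyl bromide, BrCc1ccccc1
Why: Williamson ether synthesis that spares the 5-OH (hydrogen-bonded to C4=O) and the aliphatic 3-OH, so O5 is differentiated from all other phenolic oxygens.

Step 6
Reactants: 8 7,3',4'-tri-O-benzyl-(+)-taxifolin
Product: 9 5-O-allyl-7,3',4'-tri-O-benzyl-(+)-taxifolin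
Conditions: allyl methyl carbonate (1.5 equiv), Pd(PPh3)4 (3 mol%), THF, 40 °C
Reagents that add atoms: allyl methyl carbonate, C=CCOC(=O)OC
Why: Tsuji–Trost O-allylation of the single remaining phenol without added base (methoxide appears only as the π-allyl complex forms), which protects the base-labile α-ketol and tags O5 as the only non-benzyl phenol ether.

Step 7
Reactants: 9 5-O-allyl-7,3',4'-tri-O-benzyl-(+)-taxifolin
Product: 10 5-O-allyl-7,3',4'-tri-O-benzyl-(+)-taxifolin 3-O-methanesulfonate (2α-aryl, 3β-OMs)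
Conditions: MsCl (1.3 equiv), Et3N, CH2Cl2, −20 °C
Reagents that add atoms: methanesulfonyl chloride, CS(=O)(=O)Cl
Why: sulfonylation of the only free hydroxyl with retention at C3 (O–S bond formation); low temperature and short contact with base avoid enolisation of the α-sulfonyloxy ketone.

Step 8
Reactants: 10 5-O-allyl-7,3',4'-tri-O-benzyl-(+)-taxifolin 3-O-methanesulfonate
Product: 11 (2R)-5-allyloxy-7,3',4'-tribenzyloxy-2,3-trans-3,4-trans-flavan-3,4-diol 3-O-methanesulfonate (2α-aryl, 3β-OMs, 4α-OH)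
Conditions: NaBH4, CeCl3·7H2O, THF/MeOH, −40 °C; AcOH quench at −40 °C
Reagents that add atoms: none
Why: Luche-type borohydride reduction in which axial hydride delivery to the half-chair (2-aryl and 3-OMs equatorial) gives the equatorial 4α-OH, as in the reduction of trans-dihydroflavonols to 2,3-trans-3,4-trans-flavan-3,4-diols; the diequatorial hydroxy mesylate should not close at −40 °C.

Step 9
Reactants: 11 (2R)-5-allyloxy-7,3',4'-tribenzyloxy-2,3-trans-3,4-trans-flavan-3,4-diol 3-O-methanesulfonate; 2 5,7,3',4'-tetra-O-benzyl-(+)-catechin (3 equiv)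
Product: 13 5-O-allyl-7,3',4'-tri-O-benzylepicatechin-(4β→8)-5,7,3',4'-tetra-O-benzylcatechin (upper unit 2α-aryl/3α-OH/4β-aryl), via 3α,4α-epoxyflavan 12 (not isolated)
Conditions: NaH (1.05 equiv), THF, 0 °C → rt; then CH2Cl2, 2, BF3·OEt2 (0.3 equiv), −78 → −40 °C
Reagents that add atoms: none
Why: NaH deprotonates the 4α-OH, and in the ring-flipped half-chair this oxygen is antiperiplanar to the 3β-OMs and displaces it (3-exo-tet, inversion at C3) to give oxirane 12, so that the former carbonyl oxygen becomes the 3α-oxygen, cis to the 2α-aryl group. BF3 then opens the oxirane at the benzylic C4–O bond, whose ionisation is assisted by O1, O5 and O7 of the phloroglucinol-type A ring, and C8 of 2 attacks C4 (Friedel–Crafts alkylation by an aryl epoxide; closest known types are the Lewis-acid coupling of flavan C4 ethers and the acid-mediated C4 opening of chromene oxides). The only ring closed is the oxirane, and it is opened again in the same flask, so no ring of 13 is new. C3 is fixed by SN2 inversion of the mesylate and C4 by attack anti to the departing oxygen and to the 2-aryl group (β-face), both relayed from C2 of taxifolin, which gives the 2,3-cis-3,4-trans triad. The step needs C4 rather than C3 opening (secured by the 2,4,6-trioxygenated benzylic C4) and arylation rather than a 1,2-hydride (Meinwald) shift (in the 2-aryl-equatorial half-chair the 3-O is pseudo-axial and the C3–H bond is not aligned with the C4 p-orbital; low temperature). It also needs C8 rather than C6 of 2 (the usual site of 5,7-di-O-benzylflavan-3-ols) and capture by 2 rather than by a second molecule of 12 (excess 2).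

Step 10
Reactants: 13 5-O-allyl-7,3',4'-tri-O-benzylepicatechin-(4β→8)-5,7,3',4'-tetra-O-benzylcatechin; 6 8-bromo-4β-(2-ethoxyethoxy)-5,7,3',4'-tetra-O-benzyl-(−)-epicatechin (1.2 equiv)
Product: 14 8-bromo-5,7,3',4'-tetra-O-benzylepicatechin-(4β→8)-5-O-allyl-7,3',4'-tri-O-benzylepicatechin-(4β→8)-5,7,3',4'-tetra-O-benzylcatechin
Conditions: TMSOTf (0.3 equiv), CH2Cl2, −78 → −40 °C; Et3N quench
Reagents that add atoms: none
Why: Lewis-acid ionisation of the C4 ether of 6 and Friedel–Crafts attack by C8 of the allyl-tagged ring of 13 (the position between O1 and O7 of the upper unit of a dimeric nucleophile is the usual site of chain extension, C6 of both rings being flanked by two alkoxy groups), trans to the 3α-OH of 6 to set the 4β bond; the C8–Br of 6 excludes its self-condensation and further growth.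

Step 11
Reactants: 14 the allyl-tagged, bromo-capped undecabenzyl trimer
Product: 15 the same trimer with free 5-OH on the middle unit (8-bromo-tetra-O-benzylepicatechin-(4β→8)-7,3',4'-tri-O-benzylepicatechin-(4β→8)-tetra-O-benzylcatechin)
Conditions: Pd(PPh3)4 (5 mol%), morpholine (5 equiv), THF, rt
Reagents that add atoms: none
Why: Tsuji–Trost deallylation (Pd(0) ionises the aryl allyl ether and morpholine takes up the allyl group), which unmasks the single phenol while benzyl ethers and the hindered electron-rich C–Br bond stay intact at rt.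

Step 12
Reactants: 15 the trimer with free 5-OH on the middle unit
Product: 16 the trimer with 5-O-trifluoromethanesulfonate on the middle unit
Conditions: PhNTf2 (1.5 equiv), Et3N, DMAP (cat.), CH2Cl2, rt
Reagents that add atoms: N-phenylbis(trifluoromethanesulfonimide), O=S(=O)(N(c1ccccc1)S(=O)(=O)C(F)(F)F)C(F)(F)F
Why: triflation of the only phenol with the phenol-selective triflimide reagent, which does not sulfonylate the three secondary 3-OH groups.

Step 13
Reactants: 16 the trimer with 5-O-triflate on the middle unit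
Product: 17 epicatechin-(4β→8)-epifisetinidol-(4β→8)-catechin (target, CNP0270097.1)
Conditions: H2 (1 atm), Pd(OH)2/C, Et3N (2.2 equiv), THF/MeOH/H2O, rt
Reagents that add atoms: none
Why: heterogeneous Pd hydrogenolysis of the eleven benzyl ethers together with reductive cleavage of the aryl C–Br and aryl C–OTf bonds (amine-assisted hydrogenolysis of aryl triflates), which converts C5–O of the middle unit into C5–H without touching any stereocentre.

**Compound list**

1 | (+)-catechin | Oc1cc(O)c2c(c1)O[C@H](c1ccc(O)c(O)c1)[C@@H](O)C2 | starting material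
2 | 5,7,3',4'-tetra-O-benzyl-(+)-catechin | c1ccccc1COc1cc(OCc2ccccc2)c2c(c1)O[C@H](c1ccc(OCc3ccccc3)c(OCc3ccccc3)c1)[C@@H](O)C2 | intermediate
3 | (−)-epicatechin | Oc1cc(O)c2c(c1)O[C@H](c1ccc(O)c(O)c1)[C@H](O)C2 | starting material
4 | 5,7,3',4'-tetra-O-benzyl-(−)-epicatechin | c1ccccc1COc1cc(OCc2ccccc2)c2c(c1)O[C@H](c1ccc(OCc3ccccc3)c(OCc3ccccc3)c1)[C@H](O)C2 | intermediate
5 | 8-bromo-5,7,3',4'-tetra-O-benzyl-(−)-epicatechin | c1ccccc1COc1cc(OCc2ccccc2)c2c(c1Br)O[C@H](c1ccc(OCc3ccccc3)c(OCc3ccccc3)c1)[C@H](O)C2 | intermediate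
6 | 8-bromo-4β-(2-ethoxyethoxy)-5,7,3',4'-tetra-O-benzyl-(−)-epicatechin | c1ccccc1COc1cc(OCc2ccccc2)c2c(c1Br)O[C@H](c1ccc(OCc3ccccc3)c(OCc3ccccc3)c1)[C@H](O)[C@H]2OCCOCC | intermediate
7 | (+)-taxifolin, (2R,3R)-dihydroquercetin | Oc1cc(O)c2c(c1)O[C@H](c1ccc(O)c(O)c1)[C@@H](O)C2=O | starting material
8 | 7,3',4'-tri-O-benzyl-(+)-taxifolin | c1ccccc1COc1cc(O)c2c(c1)O[C@H](c1ccc(OCc3ccccc3)c(OCc3ccccc3)c1)[C@@H](O)C2=O | intermediate
9 | 5-O-allyl-7,3',4'-tri-O-benzyl-(+)-taxifolin | c1ccccc1COc1cc(OCC=C)c2c(c1)O[C@H](c1ccc(OCc3ccccc3)c(OCc3ccccc3)c1)[C@@H](O)C2=O | intermediate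
10 | 5-O-allyl-7,3',4'-tri-O-benzyl-(+)-taxifolin 3-O-methanesulfonate | c1ccccc1COc1cc(OCC=C)c2c(c1)O[C@H](c1ccc(OCc3ccccc3)c(OCc3ccccc3)c1)[C@@H](OS(C)(=O)=O)C2=O | intermediate
11 | (2R)-5-allyloxy-7,3',4'-tribenzyloxy-2,3-trans-3,4-trans-flavan-3,4-diol 3-O-methanesulfonate (2α-aryl, 3β-OMs, 4α-OH) | c1ccccc1COc1cc(OCC=C)c2c(c1)O[C@H](c1ccc(OCc3ccccc3)c(OCc3ccccc3)c1)[C@@H](OS(C)(=O)=O)[C@@H]2O | intermediate
12 | (2R)-5-allyloxy-7,3',4'-tribenzyloxy-3α,4α-epoxyflavan (oxirane oxygen cis to the 2-aryl group) | c1ccccc1COc1cc(OCC=C)c2c(c1)O[C@H](c1ccc(OCc3ccccc3)c(OCc3ccccc3)c1)[C@@H]3O[C@@H]32 | intermediate (not isolated)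
13 | 5-O-allyl-7,3',4'-tri-O-benzylepicatechin-(4β→8)-5,7,3',4'-tetra-O-benzylcatechin | c1ccccc1COc1cc(OCC=C)c2c(c1)O[C@H](c1ccc(OCc3ccccc3)c(OCc3ccccc3)c1)[C@H](O)[C@H]2c1c(OCc3ccccc3)cc(OCc3ccccc3)c2c1O[C@H](c1ccc(OCc3ccccc3)c(OCc3ccccc3)c1)[C@@H](O)C2 | intermediate
14 | 8-bromo-5,7,3',4'-tetra-O-benzylepicatechin-(4β→8)-5-O-allyl-7,3',4'-tri-O-benzylepicatechin-(4β→8)-5,7,3',4'-tetra-O-benzylcatechin | c1ccccc1COc1cc(OCc2ccccc2)c2c(c1Br)O[C@H](c1ccc(OCc3ccccc3)c(OCc3ccccc3)c1)[C@H](O)[C@H]2c1c(OCc3ccccc3)cc(OCC=C)c2c1O[C@H](c1ccc(OCc3ccccc3)c(OCc3ccccc3)c1)[C@H](O)[C@H]2c1c(OCc3ccccc3)cc(OCc3ccccc3)c2c1O[C@H](c1ccc(OCc3ccccc3)c(OCc3ccccc3)c1)[C@@H](O)C2 | intermediate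
15 | 8-bromo-5,7,3',4'-tetra-O-benzylepicatechin-(4β→8)-7,3',4'-tri-O-benzylepicatechin-(4β→8)-5,7,3',4'-tetra-O-benzylcatechin (middle 5-OH free) | c1ccccc1COc1cc(OCc2ccccc2)c2c(c1Br)O[C@H](c1ccc(OCc3ccccc3)c(OCc3ccccc3)c1)[C@H](O)[C@H]2c1c(OCc3ccccc3)cc(O)c2c1O[C@H](c1ccc(OCc3ccccc3)c(OCc3ccccc3)c1)[C@H](O)[C@H]2c1c(OCc3ccccc3)cc(OCc3ccccc3)c2c1O[C@H](c1ccc(OCc3ccccc3)c(OCc3ccccc3)c1)[C@@H](O)C2 | intermediate
16 | the same trimer as its middle-unit 5-O-trifluoromethanesulfonate | c1ccccc1COc1cc(OCc2ccccc2)c2c(c1Br)O[C@H](c1ccc(OCc3ccccc3)c(OCc3ccccc3)c1)[C@H](O)[C@H]2c1c(OCc3ccccc3)cc(OS(=O)(=O)C(F)(F)F)c2c1O[C@H](c1ccc(OCc3ccccc3)c(OCc3ccccc3)c1)[C@H](O)[C@H]2c1c(OCc3ccccc3)cc(OCc3ccccc3)c2c1O[C@H](c1ccc(OCc3ccccc3)c(OCc3ccccc3)c1)[C@@H](O)C2 | intermediate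
17 | epicatechin-(4β→8)-epifisetinidol-(4β→8)-catechin (CNP0270097.1) | Oc1cc(O)c2c(c1)O[C@H](c1ccc(O)c(O)c1)[C@H](O)[C@H]2c1c(O)ccc2c1O[C@H](c1ccc(O)c(O)c1)[C@H](O)[C@H]2c1c(O)cc(O)c2c1O[C@H](c1ccc(O)c(O)c1)[C@@H](O)C2 | target

**Count and risks**

Total steps: 13. Longest linear sequence: 9 (steps 5–13, from taxifolin).

Steps most likely to fail:

Step 9. After Lewis-acid activation the oxirane may be lost by a 1,2-hydride shift to the flavan-3-one or by attack of a second molecule of the epoxide before C8 of 2 is alkylated; the base-induced closure itself is expected to be uneventful. Fallback, from 11: closure and opening are run together under basic conditions (K2CO3, MeOH/THF, rt), where oxirane 12 is opened at C4 by methanol trans to the 3-oxygen to give the isolable 5-O-allyl-7,3',4'-tri-O-benzyl-4β-methoxyepicatechin F1. F1 is then coupled with 2 (3 equiv) by the standard catalytic TMSOTf protocol (CH2Cl2, −78 °C); this ionises a C4 ether with a neutral 3-OH, so there is no alkoxide to drive the hydride shift. The route is rejoined at 13.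

Step 10. The cation from 6 may attack C6 of either ring of 13 instead of C8 of the middle ring, or alkylate a 3-OH. Fallback, from 11, with the order of bond formation reversed and orthogonal leaving groups: the oxirane is formed as in step 9 (NaH, THF) and opened at C4 with benzyl mercaptan (cat. BF3·OEt2, −78 °C) to give 5-O-allyl-7,3',4'-tri-O-benzyl-4β-benzylthioepicatechin F2, whose only nucleophilic ring is the allyl-tagged one. F2 is coupled with 6 (BF3·OEt2, CH2Cl2, −78 °C; the thioether is inert to the hard Lewis acid) to give the upper–middle dimer 8-bromo-tetra-O-benzylepicatechin-(4β→8)-5-O-allyl-tri-O-benzyl-4β-benzylthioepicatechin F3. Thiophilic activation of F3 (AgBF4, THF/CH2Cl2, 0 °C) with excess 2 then forms the middle–lower bond, and the route is rejoined at 14.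

Step 13. Hydrogenolysis of the hindered C5–OTf bond on the heterogeneous catalyst may be slow or incomplete, S–O cleavage may return the phenol, the amine may inhibit debenzylation, or prolonged exposure may cleave the benzylic C2–O1 bonds. Fallback, from 16: the C–OTf and C–Br bonds are first reduced in homogeneous phase (Pd(OAc)2, dppf, HCO2H, Et3N, DMF, 70 °C; Pd-catalysed formate reduction) to the undecabenzyl ether F4, which carries C5–H in the middle unit and C8–H in the upper unit. Plain hydrogenolysis of F4 (H2, Pd(OH)2/C, THF/MeOH/H2O, no amine) then gives 17.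

**Further compounds**

F1 | step 9 | 5-O-allyl-7,3',4'-tri-O-benzyl-4β-methoxyepicatechin (2,3-cis-3,4-trans) | c1ccccc1COc1cc(OCC=C)c2c(c1)O[C@H](c1ccc(OCc3ccccc3)c(OCc3ccccc3)c1)[C@H](O)[C@H]2OC
F2 | step 10 | 5-O-allyl-7,3',4'-tri-O-benzyl-4β-benzylthioepicatechin (2,3-cis-3,4-trans) | c1ccccc1COc1cc(OCC=C)c2c(c1)O[C@H](c1ccc(OCc3ccccc3)c(OCc3ccccc3)c1)[C@H](O)[C@H]2SCc1ccccc1
F3 | step 10 | 8-bromo-5,7,3',4'-tetra-O-benzylepicatechin-(4β→8)-5-O-allyl-7,3',4'-tri-O-benzyl-4β-benzylthioepicatechin | c1ccccc1COc1cc(OCc2ccccc2)c2c(c1Br)O[C@H](c1ccc(OCc3ccccc3)c(OCc3ccccc3)c1)[C@H](O)[C@H]2c1c(OCc3ccccc3)cc(OCC=C)c2c1O[C@H](c1ccc(OCc3ccccc3)c(OCc3ccccc3)c1)[C@H](O)[C@H]2SCc1ccccc1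
F4 | step 13 | 5,7,3',4'-tetra-O-benzylepicatechin-(4β→8)-7,3',4'-tri-O-benzylepifisetinidol-(4β→8)-5,7,3',4'-tetra-O-benzylcatechin | c1ccccc1COc1cc(OCc2ccccc2)c2c(c1)O[C@H](c1ccc(OCc3ccccc3)c(OCc3ccccc3)c1)[C@H](O)[C@H]2c1c(OCc3ccccc3)ccc2c1O[C@H](c1ccc(OCc3ccccc3)c(OCc3ccccc3)c1)[C@H](O)[C@H]2c1c(OCc3ccccc3)cc(OCc3ccccc3)c2c1O[C@H](c1ccc(OCc3ccccc3)c(OCc3ccccc3)c1)[C@@H](O)C2
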